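A direct plan would formylate 3,4,5-trimethoxyphenol to salicylaldehyde A1, turn a second portion of the phenol (O-isopropylation, ortho-lithiation/CO2, acylation of dimethylsulfoxonium methylide) into β-keto sulfoxonium ylide A2, join A1 and A2 by [Cp*RhCl2]2-catalysed formyl C–H activation/carbene insertion with acid cyclodehydration to flavone A3, and unmask with BCl3. Its weakest steps would be:
(a) the three-step preparation of A2, which would spend a protection, a metalation and an ylide synthesis on an aroyl donor that adds no skeletal complexity;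
(b) the trivalent-rhodium union, in which an acyl–metal flanked by OH and OMe would have to insert a carbene bearing a 2,6-dioxygenated aryl, and the doubly ortho-hindered diketone would then have to close in hot acid, all on both advanced fragments;
(c) the final BCl3 step, which would have to cleave the isopropyl ether and exactly one (5-OMe) of six methyl ethers on the finished flavone, with the 6-OMe next to the chelate and the 2'-OMe at risk.

Plan of the new route
- Cuts: C8–C8a and C4a–C5 (all of ring A) and C2–C1'. The bonds the direct plan makes (C3–C4, O1–C2) are bought inside 4H-pyran-4-one (ring C).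
- Feature used: C5(OH)–C6(OMe)–C7(OMe)–C8(H) of ring A is the C1(=O)–C2(OMe)=C3(OMe)–C4(H) array of mono-reduced dimethyl squarate. C8a=C4a is the O1–C2=C3 enol-ether bond of the γ-pyranone, whose C4=O lies peri to the phenol to be formed.
- Ring order: C (bought), then B attached at C2 by Negishi coupling, then A built last by Stille coupling, 4π-opening and 6π-closure of a 4-pyranonyl-cyclobutenone.
- Consequences: no diketone, ylide or rhodium step. The 5-OH arises free from the ketene carbonyl, so no methyl ether is ever cleaved; the only late operation is removal of one MOM group.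

Key step: step 7

Remark: compounds 11, 12, 13 and 15 are racemic; their single stereocentre disappears in step 7 and the target is achiral. 3,4,5-Trimethoxyphenol, 4H-pyran-4-one, dimethyl squarate and TMPZnCl·LiCl (THF solution) are taken as catalogue materials.

Step 1
Reactants: 1 3,4,5-trimethoxyphenol
Product: 2 1,2,3-trimethoxy-5-(methoxymethoxy)benzene
Conditions: NaH, THF/DMF, 0 °C; MOMCl, 0 °C → rt
Reagents that add atoms: chloromethyl methyl ether, COCCl
Why: Williamson-type O-alkylation of the phenoxide; the MOM ether directs the next lithiation, should tolerate zinc amides, zerovalent palladium and 100 °C, and leaves under mild acid that touches no methyl ether.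

Step 2
Reactants: 2 1,2,3-trimethoxy-5-(methoxymethoxy)benzene
Product: 4 1-iodo-2,3,4-trimethoxy-6-(methoxymethoxy)benzene, via aryllithium 3 (not isolated)
Conditions: n-BuLi, THF, 0 °C; then I2, −78 °C → rt
Reagents that add atoms: iodine, II
Why: Directed ortho-metalation and iodination; the two free ring positions are equivalent and each lies between OMOM and OMe, so one regioisomer should form without the over-iodination that an electrophilic route risks.

Step 3
Reactants: 5 4H-pyran-4-one; 4 1-iodo-2,3,4-trimethoxy-6-(methoxymethoxy)benzene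
Product: 7 2-[2,3,4-trimethoxy-6-(methoxymethoxy)phenyl]-4H-pyran-4-one, via (4-oxo-4H-pyran-2-yl)zinc chloride 6 (not isolated)
Conditions: 5 (1.3 equiv), TMPZnCl·LiCl (1.4 equiv), THF, 25 °C; then 4, Pd(OAc)2 (2 mol %), SPhos (4 mol %), THF, 50 °C
Reagents that add atoms: none
Why: α-Zincation of the γ-pyranone next to the ring oxygen by the hindered zinc amide (the C–H metalation pattern known for chromones; C2 and C6 are equivalent here) gives a ketone-tolerant heteroarylzinc, and Negishi coupling with a biarylphosphine suited to di-ortho-substituted iodides should form the C2–C1' bond.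

Step 4
Reactants: 7 2-[2,3,4-trimethoxy-6-(methoxymethoxy)phenyl]-4H-pyran-4-one
Product: 9 2-(tributylstannyl)-6-[2,3,4-trimethoxy-6-(methoxymethoxy)phenyl]-4H-pyran-4-one, via pyranonylzinc chloride 8 (not isolated)
Conditions: TMPZnCl·LiCl (1.2 equiv), THF, 25 °C; then Bu3SnCl, 25 → 50 °C
Reagents that add atoms: tributyltin chloride, CCCC[Sn](Cl)(CCCC)CCCC
Why: A second zincation at the only remaining C–H next to the ring oxygen (by analogy with chromones the positions next to the carbonyl need Lewis-acid assistance, and the arene C–H is far less acidic), followed by zinc-to-tin transmetalation, should give the stannane for the Stille coupling.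

Step 5
Reactants: 10 dimethyl squarate (3,4-dimethoxycyclobut-3-ene-1,2-dione)
Product: 11 4-hydroxy-2,3-dimethoxycyclobut-2-en-1-one (racemic)
Conditions: LiAlH(Ot-Bu)3 (1.05 equiv), THF, −78 °C; then cold pH 7 buffer
Reagents that add atoms: none
Why: Chemoselective 1,2-reduction of one carbonyl by a bulky alkoxyaluminium hydride; the product alkoxide is a far less electrophilic vinylogous ester, so reduction should stop after one hydride, and the new stereocentre forms racemic and is erased in step 7.

Step 6
Reactants: 11 4-hydroxy-2,3-dimethoxycyclobut-2-en-1-one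
Product: 12 4-chloro-2,3-dimethoxycyclobut-2-en-1-one (racemic)
Conditions: Me2C=C(Cl)NMe2 (1.1 equiv), CH2Cl2, 0 °C; concentrated cold and used at once
Reagents that add atoms: 1-chloro-N,N,2-trimethylprop-1-en-1-amine, CC(C)=C(Cl)N(C)C
Why: Neutral deoxychlorination of an allylic, hemiacetal-like alcohol with an α-chloroenamine (the method used for glycosyl chlorides) avoids the acid that would expel methanol, and the conjugated 4-chloro isomer is the thermodynamic outcome of any allylic equilibration.

Step 7
Reactants: 9 2-(tributylstannyl)-6-[2,3,4-trimethoxy-6-(methoxymethoxy)phenyl]-4H-pyran-4-one; 12 4-chloro-2,3-dimethoxycyclobut-2-en-1-one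
Product: 16 5-hydroxy-6,7-dimethoxy-2-[2,3,4-trimethoxy-6-(methoxymethoxy)phenyl]-4H-chromen-4-one, via pyranonyl-cyclobutenone 13 (not isolated), via dienylketene 14 (not isolated), via dienone tautomer 15 (not isolated)
Conditions: 12 (1.3 equiv), PdCl2(PhCN)2 (5 mol %), tri(2-furyl)phosphine (10 mol %), dioxane, 50 °C; then 100 °C
Reagents that add atoms: none
Why: Proposed new method: zerovalent palladium should insert into the allylic, α-keto C4–Cl bond of 12 to give an η3-oxocyclobutenyl palladium chloride, the pyranonyl group is transferred from tin and reductive elimination at the unsubstituted terminus C4 gives 13, which at 100 °C opens by conrotatory 4π-electrocyclic ring opening to dienylketene 14 and closes by disrotatory 6π-electrocyclisation of the ketene carbon onto pyranone C3 to dienone 15, whose C4a–H enolises to the phenol. The closest known reaction type is the palladium-catalysed Stille coupling of 4-chlorocyclobut-2-enones with alkenyl- and 2-heteroarylstannanes followed by thermal ring expansion to phenols and benzo-fused heteroarenes; new here are the 4-oxopyran-2-ylstannane partner, the 2,3-dimethoxy chloride and the closure onto a γ-pyranone. Ring A is closed at C4a–C5 by the 6π-electrocyclisation of the all-carbon triene C5=C6–C7=C8–C8a=C4a after C8–C8a has been made by the coupling, and the closure is polarity-matched because pyranone C3 is the nucleophilic α-carbon of a vinylogous ester and the ketene carbon is the electrophile. No stereocentre is formed, and the racemic centres of 12, 13 and 15 are erased on aromatisation. Two selectivities are needed: coupling at C4 and not at C2 of the allyl unit, secured because C2 is fully substituted and C4 coupling keeps the enone conjugated, and closure at a single site, secured because the other neighbour of the pyranone carbon is the ring oxygen and because ring opening is reversible, so only the ketene with the pyranone turned inward is drained. The ketene oxygen becomes the chelated 5-OH and the two squarate methoxy groups become 6-OMe and 7-OMe, so ring A should arrive in its final oxidation and protection state.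

Step 8
Reactants: 16 5-hydroxy-6,7-dimethoxy-2-[2,3,4-trimethoxy-6-(methoxymethoxy)phenyl]-4H-chromen-4-one
Product: 17 5-hydroxy-2-(6-hydroxy-2,3,4-trimethoxyphenyl)-6,7-dimethoxy-4H-chromen-4-one (5,6'-dihydroxy-6,7,2',3',4'-pentamethoxyflavone)
Conditions: 2 M HCl, MeOH/THF, 50 °C
Reagents that add atoms: none
Why: Acid-catalysed cleavage of the MOM acetal by transacetalisation to methanol; aryl methyl ethers are inert to dilute HCl at 50 °C, so the five methoxy groups and both phenols should emerge exactly as in the target.

**Compound list**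
1 | 3,4,5-trimethoxyphenol | COc1cc(O)cc(OC)c1OC | starting material
2 | 1,2,3-trimethoxy-5-(methoxymethoxy)benzene | COCOc1cc(OC)c(OC)c(OC)c1 | intermediate
3 | [2,3,4-trimethoxy-6-(methoxymethoxy)phenyl]lithium | [Li]c1c(OCOC)cc(OC)c(OC)c1OC | intermediate
4 | 1-iodo-2,3,4-trimethoxy-6-(methoxymethoxy)benzene | COCOc1cc(OC)c(OC)c(OC)c1I | intermediate
5 | 4H-pyran-4-one | O=c1ccocc1 | starting material
6 | (4-oxo-4H-pyran-2-yl)zinc chloride | O=c1ccoc([Zn]Cl)c1 | intermediate
7 | 2-[2,3,4-trimethoxy-6-(methoxymethoxy)phenyl]-4H-pyran-4-one | COCOc1cc(OC)c(OC)c(OC)c1-c1cc(=O)cco1 | intermediate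
8 | {4-oxo-6-[2,3,4-trimethoxy-6-(methoxymethoxy)phenyl]-4H-pyran-2-yl}zinc chloride | COCOc1cc(OC)c(OC)c(OC)c1-c1cc(=O)cc([Zn]Cl)o1 | intermediate
9 | 2-(tributylstannyl)-6-[2,3,4-trimethoxy-6-(methoxymethoxy)phenyl]-4H-pyran-4-one | CCCC[Sn](CCCC)(CCCC)c1cc(=O)cc(-c2c(OCOC)cc(OC)c(OC)c2OC)o1 | intermediate
10 | dimethyl squarate (3,4-dimethoxycyclobut-3-ene-1,2-dione) | COC1=C(OC)C(=O)C1=O | starting material
11 | 4-hydroxy-2,3-dimethoxycyclobut-2-en-1-one (racemic) | COC1=C(OC)C(O)C1=O | intermediate
12 | 4-chloro-2,3-dimethoxycyclobut-2-en-1-one (racemic) | COC1=C(OC)C(Cl)C1=O | intermediate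
13 | 2,3-dimethoxy-4-{4-oxo-6-[2,3,4-trimethoxy-6-(methoxymethoxy)phenyl]-4H-pyran-2-yl}cyclobut-2-en-1-one (racemic) | COC1=C(OC)C(c2cc(=O)cc(-c3c(OCOC)cc(OC)c(OC)c3OC)o2)C1=O | intermediate
14 | (3E)-2,3-dimethoxy-4-{4-oxo-6-[2,3,4-trimethoxy-6-(methoxymethoxy)phenyl]-4H-pyran-2-yl}buta-1,3-dien-1-one (ketene carbon and pyranone cis across C3=C4) | O=C=C(OC)/C(OC)=C\c1cc(=O)cc(-c2c(OCOC)cc(OC)c(OC)c2OC)o1 | intermediate
15 | 6,7-dimethoxy-2-[2,3,4-trimethoxy-6-(methoxymethoxy)phenyl]-4aH-chromene-4,5-dione (racemic) | COC1=C(OC)C(=O)C2C(=O)C=C(c3c(OCOC)cc(OC)c(OC)c3OC)OC2=C1 | intermediate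
16 | 5-hydroxy-6,7-dimethoxy-2-[2,3,4-trimethoxy-6-(methoxymethoxy)phenyl]-4H-chromen-4-one | COCOc1cc(OC)c(OC)c(OC)c1-c1cc(=O)c2c(O)c(OC)c(OC)cc2o1 | intermediate
17 | 5-hydroxy-2-(6-hydroxy-2,3,4-trimethoxyphenyl)-6,7-dimethoxy-4H-chromen-4-one | COc1cc(O)c(-c2cc(=O)c3c(O)c(OC)c(OC)cc3o2)c(OC)c1OC | target

Total steps: 8. Longest linear sequence: 6 (steps 1, 2, 3, 4, 7, 8); steps 5 and 6 form a two-step branch that joins at step 7.

Steps most likely to fail

Step 7 (proposed new method). Transmetalation from the electron-poor, α-oxygenated stannane may be slow, so that the labile chloride ionises or hydrolyses before coupling; the coupling may also occur at the substituted allyl terminus, or the ketene may oligomerise instead of cyclising. The fallback uses known chemistry only, sets out from 1 and 4 and comes back to the route at 17. Friedel–Crafts acetylation of 1 (AcOH, BF3·OEt2, 90 °C) would give 1-(6-hydroxy-2,3,4-trimethoxyphenyl)ethan-1-one F1. Condensation with DMF dimethyl acetal would give (E)-3-(dimethylamino)-1-(6-hydroxy-2,3,4-trimethoxyphenyl)prop-2-en-1-one F2, which should close in HCl to 5,6,7-trimethoxy-4H-chromen-4-one F3. C2-zincation with TMPZnCl·LiCl would give (5,6,7-trimethoxy-4-oxo-4H-chromen-2-yl)zinc chloride F4, and Negishi coupling with iodide 4 (Pd(OAc)2, SPhos) would give 5,6,7-trimethoxy-2-[2,3,4-trimethoxy-6-(methoxymethoxy)phenyl]-4H-chromen-4-one F5. BCl3 (CH2Cl2, −78 → 0 °C) would then remove the MOM group and, through the C4=O chelate, only the 5-OMe, to give 17. This gives up the freedom from demethylation but keeps the C2–C1' disconnection.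

Step 6. Ionisation at C4 may be followed by loss of a methyl group, collapsing the ring to the dione oxidation level, or the chloride may hydrolyse on handling. The fallback sets out from 10 and comes back to the route at 16. Compound 10 would be reduced as in step 5 and the aluminium alkoxide trapped cold with methyl chloroformate to give 2,3-dimethoxy-4-oxocyclobut-2-en-1-yl methyl carbonate F6, a halide-free electrophile that never passes through the free alcohol or the chloride. Under zerovalent palladium it should ionise with loss of CO2 to the same η3-oxocyclobutenyl intermediate and methoxide, which takes up the tin of stannane 9 (Stille coupling of an allylic carbonate), and heating would lead through 13 to 16.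

Step 3. Oxidative addition and transmetalation at the di-ortho-substituted, electron-rich iodide may be slow while the zincated pyranone decays by ring opening or homocoupling. The fallback sets out from 2 (through aryllithium 3) and comes back to the route at 7; it builds ring C on ring B instead of coupling to it. Quenching 3 with CO2 would give 2,3,4-trimethoxy-6-(methoxymethoxy)benzoic acid F7, and 1-chloro-N,N,2-trimethylprop-1-en-1-amine would give 2,3,4-trimethoxy-6-(methoxymethoxy)benzoyl chloride F8. C-acylation of the lithium enolate of (E)-4-methoxybut-3-en-2-one (LiHMDS, THF, −78 °C) would give (E)-5-methoxy-1-[2,3,4-trimethoxy-6-(methoxymethoxy)phenyl]pent-4-ene-1,3-dione F9. Mild acid (PPTS, toluene, 60 °C, chosen to spare the MOM ether) should close the pyranone by conjugate addition of the enol oxygen and loss of methanol, giving 7.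

Further compounds
F1 | step 7 | 1-(6-hydroxy-2,3,4-trimethoxyphenyl)ethan-1-one | CC(=O)c1c(O)cc(OC)c(OC)c1OC
F2 | step 7 | (E)-3-(dimethylamino)-1-(6-hydroxy-2,3,4-trimethoxyphenyl)prop-2-en-1-one | CN(C)/C=C/C(=O)c1c(O)cc(OC)c(OC)c1OC
F3 | step 7 | 5,6,7-trimethoxy-4H-chromen-4-one | COc1cc2occc(=O)c2c(OC)c1OC
F4 | step 7 | (5,6,7-trimethoxy-4-oxo-4H-chromen-2-yl)zinc chloride | COc1cc2oc([Zn]Cl)cc(=O)c2c(OC)c1OC
F5 | step 7 | 5,6,7-trimethoxy-2-[2,3,4-trimethoxy-6-(methoxymethoxy)phenyl]-4H-chromen-4-one | COCOc1cc(OC)c(OC)c(OC)c1-c1cc(=O)c2c(OC)c(OC)c(OC)cc2o1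
F6 | step 6 | 2,3-dimethoxy-4-oxocyclobut-2-en-1-yl methyl carbonate | COC(=O)OC1C(OC)=C(OC)C1=O
F7 | step 3 | 2,3,4-trimethoxy-6-(methoxymethoxy)benzoic acid | COCOc1cc(OC)c(OC)c(OC)c1C(=O)O
F8 | step 3 | 2,3,4-trimethoxy-6-(methoxymethoxy)benzoyl chloride | COCOc1cc(OC)c(OC)c(OC)c1C(=O)Cl
F9 | step 3 | (E)-5-methoxy-1-[2,3,4-trimethoxy-6-(methoxymethoxy)phenyl]pent-4-ene-1,3-dione | CO/C=C/C(=O)CC(=O)c1c(OC)c(OC)c(OC)cc1OCOC
A1 | direct plan | 6-hydroxy-2,3,4-trimethoxybenzaldehyde | O=Cc1c(O)cc(OC)c(OC)c1OC
A2 | direct plan | 2-[dimethyl(oxo)-λ6-sulfanylidene]-1-(6-isopropoxy-2,3,4-trimethoxyphenyl)ethan-1-one | CS(C)(=O)=CC(=O)c1c(OC(C)C)cc(OC)c(OC)c1OC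
A3 | direct plan | 2-(6-isopropoxy-2,3,4-trimethoxyphenyl)-5,6,7-trimethoxy-4H-chromen-4-one | COc1cc(OC(C)C)c(-c2cc(=O)c3c(OC)c(OC)c(OC)cc3o2)c(OC)c1OC
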